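At 1.33 h Thursday's flask had given 19.9% product, and at 10.0 h it had given 66.4%. Two chemists read that slowing differently before a new set of flasks was charged.

| flask | substrate | partner | precatalyst | temperature | remark | time |
|---|---|---|---|---|---|---|
| Monday's | 0.20 M | 1.05 equiv | 2.5 mol% | 5 °C | run made earlier |  |
| Thursday's | 0.20 M | 1.05 equiv | 3.8 mol% | 48 °C | run made earlier |  |
| gamma | 0.20 M | 1.05 equiv | 5 mol% | 85 °C |  | 2.0 h |
| zeta | 0.20 M | 1.05 equiv | 5 mol% | 10 °C |  | 2.0 h |
| delta | 0.20 M | 1.05 equiv | 5 mol% | 35 °C |  | 2.0 h |
| eta | 0.20 M | 1.05 equiv | 5 mol% | 60 °C |  | 2.0 h |

- Monday's (time / h: product / %, substrate / %): 10.0: 3.5, 96.8; 25.0: 7.1, 92.5; 48.0: 13.9, 84.9; 72.0: 19.5, 79.0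
- Thursday's (time / h: product / %, substrate / %): 1.33: 19.9, 80.5; 3.00: 36.9, 62.8; 6.00: 54.4, 46.4; 10.0: 66.4, 32.2

(each reading ± 0.5 percentage points)

- the flask with the highest amount of product, in percent of the substrate charged ("all alike" if they lie within 1.5 percentage points) (gamma / zeta / delta / eta / all alike)
- final product, as a percentage of the substrate charged, in gamma
- final product, as a percentage of the substrate charged, in zeta
- final product, as a percentage of the substrate charged, in delta
- final product, as a percentage of the substrate charged, in eta

The first chemist treats partner as constant, the pseudo-first-order reading, so substrate should fall by a fixed half-life. Thursday's first reading gives 4.25 h, which would leave 19.6% substrate at 10.0 h, yet the flask read 32.2%.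

The second chemist notes that partner is charged nearly equal to substrate and falls with it, so the rate sinks with the square of what is left. Then the product share is n/(1+n), where n counts the hours in units of the half-time, the time by which half of the substrate has reacted. Thursday's last reading gives a half-time of 5.06 h, and this is the quantity to carry. That predicts 37.2% product at 3.00 h, and a different reading there shows 36.9%.

The forecast sides with the second chemist: 2% in zeta, 15% in delta, 54% in eta and 85% in gamma, so gamma leads. It warns about the hottest flask, that “the equilibrium could shift or the catalyst could die there”.

My own reckoning reads that gamma figure on the same count: it means a half-time of 0.353 h in gamma, which is 5.67 half-times in 2.0 h, and shorter than Thursday's 5.06 h. Granted the same starting speed, the first chemist's exponential gives 99.7% product in gamma, more than the forecast's 85%.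

    precatalyst ⇌ catalyst (K = 0.110, k = 0.00100 /s, Ea = 89.0 kJ/mol, ΔH = 28.0 kJ/mol)
    substrate + partner + catalyst → catalyst + product (k = 0.130 /M²/s, Ea = 36.0 kJ/mol)
    (constants at 35 °C)

The simulation gives 84.0% product in gamma, and gamma leads, with 53.6% in eta, 16.2% in delta and 1.97% in zeta. The second chemist's view stands against the first chemist's 99.7%. Gamma passed 50.0% conversion at 0.417 h, later than the 0.353 h read from the forecast, so gamma's half-time stands below Thursday's 5.06 h by a factor of 12.1. The first chemist would have been right in zeta: its count is 0.0201, and an exponential on that count gives 1.99%, within the 0.5 percentage points scatter of 1.97%.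

The same count serves on a second flask, gamma's recipe charged at 0.080 M substrate. Partner and precatalyst are charged on the substrate and fall with it, so Thursday's 5.06 h divided by that factor, which is gamma's 0.417 h, grows with the square of the dilution to 2.61 h. The count in 2.0 h is then 0.768, which gives 43.4% product, and that neighbour flask computes to 43.3%.

(The earlier runs and the new flask are simulated with made-up constants; the scatter is artificial.)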